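**Retrosynthetic overview**
- Target ⇒ aryl ether aldehyde + enolised 6-(4-hydroxyphenyl)hex-5-ene-2,4-dione; the last C=C comes from a boron-templated (Pabon) aldol condensation, the laboratory counterpart of the curcuminoid chain assembly.
- Aryl ether aldehyde ⇒ vanillin + ring vinyl epoxide (π-allylpalladium opening, cis-1,4, net retention); vinyl epoxide ⇒ endoperoxide (PPh3 deoxygenation, same flask).
- Endoperoxide ⇒ α-turmerone + singlet oxygen, mirroring the presumed biogenetic oxygenation of the ring diene; one [4+2] sets both ring C–O stereocentres cis to each other and anti to the side chain.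
- Ring order: the 2,3-dioxabicyclo[2.2.2]octene peroxide ring is the only ring made, and it comes first; it is contracted to the oxirane and then opened. The cyclohexene and both benzene rings are bought.

Assumption: 1 is natural (+)-α-turmerone of (6S,1'R) configuration, bought as such or chromatographed from cheap commercial turmeric oil, and used fresh because it autoxidises to ar-turmerone.

Ring locants used below (bisabolane numbering): C1 carries the side chain, C2 the aryloxy oxygen, C3=C4 is the alkene (methyl on C4), C5 carries the hydroxyl, C6 is CH2.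

**Step 1**
Reactants: 1 (+)-α-turmerone, (6S)-2-methyl-6-[(1R)-4-methylcyclohexa-2,4-dien-1-yl]hept-2-en-4-one
Product: 2 anti-endoperoxide, (6S)-2-methyl-6-[(1R,4S,7R)-5-methyl-2,3-dioxabicyclo[2.2.2]oct-5-en-7-yl]hept-2-en-4-one (O–O bridge from C2 to C5 on the ring face opposite the C1 side chain)
Conditions: O2 (1 atm), 5,10,15,20-tetraphenylporphyrin (0.5 mol%), white LED, CH2Cl2, −40 °C; chromatography removes the minor syn diastereomer
Reagents that add atoms: dioxygen (reacting as singlet oxygen), O=O
Why: Singlet-oxygen [4+2] cycloaddition (hetero-Diels–Alder endoperoxidation) is fast on the cisoid ring diene and slow on the electron-poor side-chain enone, it is suprafacial so the new C2–O and C5–O centres are necessarily cis, and oxygen approaches the diene face opposite the C1 side chain to give the 2R,5S isomer as the major, separable product (about 2:1 expected by analogy with α-phellandrene).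

**Step 2**
Reactants: 2 anti-endoperoxide; 3 vanillin (4-hydroxy-3-methoxybenzaldehyde)
Product: 5 4-{[(1R,4S,6R)-4-hydroxy-3-methyl-6-[(2S)-6-methyl-4-oxohept-5-en-2-yl]cyclohex-2-en-1-yl]oxy}-3-methoxybenzaldehyde, via vinyl epoxide 4 (not isolated)
Conditions: PPh3 (1.05 equiv), THF, −20 to 0 °C; then 3 (1.2 equiv), Pd(PPh3)4 (5 mol%), 0 °C to rt
Reagents that add atoms: none
Why: Phosphine deoxygenation of the 1,4-endoperoxide gives the vinyl epoxide because the C5 alkoxide closes onto the tertiary allylic terminus C4 in a syn SN2' expulsion of Ph3P=O from C2 (C5–O configuration retained), and Tsuji–Trost allylic etherification then proceeds by anti ionisation of the C4–O bond by zerovalent palladium and anti attack of the acidic vanillin phenoxide at the distal, non-quaternary C2 terminus, so net retention places the C2 aryloxy group cis to the C5 hydroxyl and trans to the C1 side chain.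

**Step 3**
Reactants: 6 4-hydroxybenzaldehyde; 7 acetylacetone (pentane-2,4-dione, 3 equiv)
Product: 8 (1E,4Z)-5-hydroxy-1-(4-hydroxyphenyl)hexa-1,4-dien-3-one (chelated enol of (E)-6-(4-hydroxyphenyl)hex-5-ene-2,4-dione)
Conditions: B2O3 (1.5 equiv), B(OnBu)3 (2 equiv), n-BuNH2 (0.1 equiv, added slowly), EtOAc, 70 °C; then 0.4 M aq. HCl, 60 °C
Reagents that add atoms: none
Why: Pabon boron-templated aldol (Knoevenagel-type) condensation, in which chelation of the diketone to boron blocks the central carbon and acidifies the terminal methyl groups, the threefold excess of 7 holds the reaction at mono-condensation, and the E alkene forms under thermodynamic control.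

**Step 4**
Reactants: 5 aryl ether aldehyde; 8 enolised 6-(4-hydroxyphenyl)hex-5-ene-2,4-dione
Product: 9 demethoxybisabolocurcumin ether (target), (1E,4Z,6E)-5-hydroxy-7-[4-{[(1R,4S,6R)-4-hydroxy-3-methyl-6-[(2S)-6-methyl-4-oxohept-5-en-2-yl]cyclohex-2-en-1-yl]oxy}-3-methoxyphenyl]-1-(4-hydroxyphenyl)hepta-1,4,6-trien-3-one
Conditions: B2O3 (0.7 equiv), B(OnBu)3 (2 equiv), n-BuNH2 (0.2 equiv, added slowly), EtOAc, 60 °C; then 10% aq. AcOH, 40 °C
Reagents that add atoms: none
Why: Second Pabon boron-templated aldol condensation, in which the boron chelate of 8 leaves only its terminal methyl nucleophilic and this condenses with the aromatic aldehyde of 5 much faster than the unactivated side-chain ketone can react, giving the E styryl bond without touching the four existing stereocentres, while the mild acetic acid work-up frees the diketone without ionising the allylic aryl ether.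

**Compound list**
1 | (+)-α-turmerone, (6S)-2-methyl-6-[(1R)-4-methylcyclohexa-2,4-dien-1-yl]hept-2-en-4-one | CC1=CC[C@@H](C=C1)[C@@H](C)CC(=O)C=C(C)C | starting material
2 | anti-endoperoxide, (6S)-2-methyl-6-[(1R,4S,7R)-5-methyl-2,3-dioxabicyclo[2.2.2]oct-5-en-7-yl]hept-2-en-4-one | CC1=C[C@@H]2OO[C@H]1C[C@@H]2[C@@H](C)CC(=O)C=C(C)C | intermediate
3 | vanillin, 4-hydroxy-3-methoxybenzaldehyde | COc1cc(C=O)ccc1O | starting material
4 | vinyl epoxide, (6S)-2-methyl-6-[(1R,4R,6S)-1-methyl-7-oxabicyclo[4.1.0]hept-2-en-4-yl]hept-2-en-4-one (oxirane on C4–C5, anti to the side chain) | C1=C[C@@]2(C)O[C@H]2C[C@@H]1[C@@H](C)CC(=O)C=C(C)C | intermediate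
5 | 4-{[(1R,4S,6R)-4-hydroxy-3-methyl-6-[(2S)-6-methyl-4-oxohept-5-en-2-yl]cyclohex-2-en-1-yl]oxy}-3-methoxybenzaldehyde | COc1cc(C=O)ccc1O[C@H]1C=C(C)[C@@H](O)C[C@@H]1[C@@H](C)CC(=O)C=C(C)C | intermediate
6 | 4-hydroxybenzaldehyde | O=Cc1ccc(O)cc1 | starting material
7 | acetylacetone, pentane-2,4-dione | CC(=O)CC(C)=O | starting material
8 | (1E,4Z)-5-hydroxy-1-(4-hydroxyphenyl)hexa-1,4-dien-3-one | C/C(O)=C/C(=O)/C=C/c1ccc(O)cc1 | intermediate
9 | demethoxybisabolocurcumin ether | COc1cc(/C=C/C(O)=C/C(=O)/C=C/c2ccc(O)cc2)ccc1O[C@H]1C=C(C)[C@@H](O)C[C@@H]1[C@@H](C)CC(=O)C=C(C)C | target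

**Totals and risks**
Total step count: 4. Longest linear sequence: 3 steps (1 → 2 → 5 → 9); step 3 is a one-step side branch.

The three steps most likely to fail:

Step 1. Facial selectivity is only moderate, and ene oxygenation or aromatisation to ar-turmerone can compete. The fallback sets out from 1 and drops the peroxide: dimethyldioxirane (acetone, −40 °C, acid-free) epoxidises the most electron-rich, trisubstituted C4=C5 alkene of the diene directly. It comes back to the route at 4, at the palladium stage of step 2, and makes no compound outside the list (F0). Facial control then rests on the more remote C1 centre, so 5 may need separation from its 2,5-bis-epimer.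

Step 2. The phosphine could deliver the regioisomeric 2,3-epoxide. The π-allylpalladium intermediate could also lose a hydride from C5 or be attacked at C4. The fallback sets out from 2 and keeps both peroxide oxygens, making the aryl–O bond instead of the allyl–O bond, so C2 cannot change configuration:
- Zn dust and AcOH (CH2Cl2, 0 °C) cleave only the O–O bond to give (6S)-6-[(1R,2R,5S)-2,5-dihydroxy-4-methylcyclohex-3-en-1-yl]-2-methylhept-2-en-4-one F1.
- TBSCl and imidazole (DMF, −20 °C) silylate the less hindered C5 hydroxyl to give (6S)-6-[(1R,2R,5S)-5-{[tert-butyl(dimethyl)silyl]oxy}-2-hydroxy-4-methylcyclohex-3-en-1-yl]-2-methylhept-2-en-4-one F2.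
- Chan–Lam O-arylation of the C2 hydroxyl with (4-formyl-2-methoxyphenyl)boronic acid (COc1cc(C=O)ccc1B(O)O; Cu(OAc)2, 4-(dimethylamino)pyridine, O2, 4 Å sieves, CH2Cl2, rt) gives 4-{[(1R,4S,6R)-4-{[tert-butyl(dimethyl)silyl]oxy}-3-methyl-6-[(2S)-6-methyl-4-oxohept-5-en-2-yl]cyclohex-2-en-1-yl]oxy}-3-methoxybenzaldehyde F3.
- HF·pyridine (THF, 0 °C) removes the silyl group, and the sequence comes back at 5.

Step 4. The chelate of 8 is a weak, conjugated nucleophile and 5 is a deactivated alkoxybenzaldehyde, so the heating needed may damage the allylic aryl ether or bring the side-chain ketone into play. The fallback sets out from 5 and reverses the order of chain assembly, so that a different C=C is formed last: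
- 5 is condensed with a fivefold excess of the more reactive boron chelate of 7 (same template, 40 °C) to give (3Z,5E)-4-hydroxy-6-[4-{[(1R,4S,6R)-4-hydroxy-3-methyl-6-[(2S)-6-methyl-4-oxohept-5-en-2-yl]cyclohex-2-en-1-yl]oxy}-3-methoxyphenyl]hexa-3,5-dien-2-one F4.
- F4 is then condensed at its methyl group with excess cheap 6, so the styryl bond on the 4-hydroxyphenyl side is made last, and the sequence comes back at 9.

**Further compounds**
F0 | step 1 | none | none
F1 | step 2 | (6S)-6-[(1R,2R,5S)-2,5-dihydroxy-4-methylcyclohex-3-en-1-yl]-2-methylhept-2-en-4-one | O[C@H]1C=C(C)[C@@H](O)C[C@@H]1[C@@H](C)CC(=O)C=C(C)C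
F2 | step 2 | (6S)-6-[(1R,2R,5S)-5-{[tert-butyl(dimethyl)silyl]oxy}-2-hydroxy-4-methylcyclohex-3-en-1-yl]-2-methylhept-2-en-4-one | O[C@H]1C=C(C)[C@@H](O[Si](C)(C)C(C)(C)C)C[C@@H]1[C@@H](C)CC(=O)C=C(C)C
F3 | step 2 | 4-{[(1R,4S,6R)-4-{[tert-butyl(dimethyl)silyl]oxy}-3-methyl-6-[(2S)-6-methyl-4-oxohept-5-en-2-yl]cyclohex-2-en-1-yl]oxy}-3-methoxybenzaldehyde | COc1cc(C=O)ccc1O[C@H]1C=C(C)[C@@H](O[Si](C)(C)C(C)(C)C)C[C@@H]1[C@@H](C)CC(=O)C=C(C)C
F4 | step 4 | (3Z,5E)-4-hydroxy-6-[4-{[(1R,4S,6R)-4-hydroxy-3-methyl-6-[(2S)-6-methyl-4-oxohept-5-en-2-yl]cyclohex-2-en-1-yl]oxy}-3-methoxyphenyl]hexa-3,5-dien-2-one | COc1cc(/C=C/C(O)=C/C(C)=O)ccc1O[C@H]1C=C(C)[C@@H](O)C[C@@H]1[C@@H](C)CC(=O)C=C(C)C
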